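## The problem

The target 22 (CNP0253987.1) is a 1,1-diarylpropane. One sp3 carbon carries a hydrogen, a 4-hydroxyphenyl ring (ring C), C1 of a 2,4-dihydroxyphenyl ring (ring B) and a two-carbon tether to a 4-hydroxy-2-methoxyphenyl ring (ring A). Ring B also carries at C5 a 3-(4-hydroxyphenyl)-3-oxopropyl arm ending in ring D, so the molecule is a dihydrochalcone as well. The methine is the only stereocentre and, read from the SMILES, is (R); nothing in the molecule can relay configuration to it, so a catalyst must set it. Rings B and C, both bonded to it, are para-oxygenated benzene rings of similar size and donor strength, so a method that has to tell one aryl group from the other has little to work with. Ring B is 1,2,4,5-tetrasubstituted and as electron-rich as ring A, so the C5 arm needs a positional marker present from the start. The four free phenols, the aryl ketone and the doubly benzylic C–H between two electron-rich rings (open to hydride abstraction and to ionisation) call for phenol protection that comes off last under neutral conditions. The enabling feature is that in ring C the oxygen at C4 is para to C1, the carbon on the stereocentre. C1 and C2 can therefore come from a terminal alkyne on the stereocentre and C3–C6 from a 2-silyloxybutadiene, so the stereocentre can be set while ring C is still a slim ethynyl group.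

## Retrosynthesis

**22 from 20.** No skeletal bond is cut. The four phenols are written as benzyl ethers and the arm as its enone, so that one hydrogenation over palladium on carbon saturates the C=C (giving 21 in the flask) and frees all phenols. Benzyl is chosen because it survives base, fluoride, hydride, brief acid and the cobalt step, and leaves without acid or oxidant.

**20 from 16 and 19.** The bond between C5 of ring B and the β-carbon of the arm is cut, a Mizoroki–Heck coupling forward. The bromine of 16 has marked C5 since the first building block, which avoids choosing between rings A and B in a late electrophilic substitution. Enone 19 comes in one step from commercial ketone 17 by α-methylenation, through Mannich base 18.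

**16 from 14 from 13.** These are functional-group changes only. The aryl trimethylsilyl ether 14 is too labile for the Heck step and a free phenol would add to enone 19, so silicon is exchanged for benzyl through phenoxide 15. Compound 14 is the dehydrogenation product of cyclohexa-1,4-diene 13.

**13 from 11 and 12.** Two ring-C bonds are cut, each joining an alkyne carbon of 11 to a terminus of diene 12. This removes a whole oxygenated aryl ring and leaves an ethynyl group. The forward cobalt-catalysed [4+2] must place the silyloxy carbon para to the substituent and must leave the propargylic stereocentre, the aryl bromide and the benzyl ethers alone.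

**11 from 10 from 9 from 8.** Desilylation of 10 gives the terminal alkyne. The methylene next to ring A in 10 comes from ketone 8 by reduction to alcohol 9 and ionic deoxygenation. The ketone was needed only to activate the alkene for the stereo-setting step.

**8 from 6 and 7.** The bond between the stereocentre and the alkynyl carbon is cut, an asymmetric conjugate alkynylation of chalcone 6 with silylacetylene 7 forward. The alternative of adding an aryl group here is kept only as a fallback, because a linear alkynyl group is a smaller migrating group for the hindered β-carbon of 6. The catalyst has to choose an enone face, not distinguish two aryl groups.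

**6 from 2 and 4; 2 from 1; 4 from 3.** The enone C=C is cut by Claisen–Schmidt condensation, through aldol adduct 5. Aldehyde 2 and ketone 4 are the benzyl ethers of commercial 1 and 3. The bromine of 1 becomes the C5 marker of ring B.

## Roads not taken

**Alternative 1:** The cut is the aryl C2–O bond of ring B. 3,3-Bis[4-(benzyloxy)phenyl]propanoic acid A2 is achiral, and its two identical rings become rings B and C.
- Forward step: Pd(OAc)2 with a chiral mono-protected amino acid and PhI(OAc)2 palladates an ortho C–H bond of one enantiotopic ring under carboxylate direction. Oxidation to tetravalent palladium and C–O reductive elimination close the dihydrocoumarin A1 and create the stereocentre.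
- Merits: the two aryl groups are told apart by the very oxygen the target needs, in one step from a trivially made acid. The lactone carbonyl is then a handle for attaching ring A.
- Weak points: enantioselective C–H lactonisation of this kind is established for five-membered ring closure from diarylacetic acids. Here a six-membered lactone must form through a larger palladacycle with the prochiral carbon one atom further from the metal, and the oxidant meets two electron-rich benzyloxyarenes. After A1, ring B has no marker at the arm position, which must be distinguished from the equally activated ortho positions of the pendant benzyloxyphenyl ring. Attaching ring A by lactone opening leaves the same benzylic oxygen to remove as in the chosen route.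
- Comparison: this road reaches the stereocentre in fewer steps and is the more elegant answer to the two-similar-rings problem. The chosen plan sets against it known reaction types at every step and a bromine marker fixed before any selectivity question arises.

**Alternative 2:** The cut is the C1–C6 bond of ring B. The ring is assembled from the open-chain 1,3-diketone dimethyl acetal A4, which already carries the stereocentre, the ring-A tether, ring C and the dithiane-masked arm.
- Forward step: TsOH in wet solvent frees the aldehyde. The terminal α-carbon of the diketone adds to it, and dehydration and enolisation give resorcinol A3.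
- Merits: the substitution pattern of ring B is fixed by construction, with no halogen marker and no palladium coupling, and the conditions are mild.
- Weak points: A4 is a long branched chain whose assembly needs many C–C bond formations, and its stereocentre still has to be set by a separate asymmetric step, so the central problem is only moved. The freed aldehyde sits next to a ketone and will exist as an enolised β-keto aldehyde, a poor electrophile that is prone to deformylation, and O-cyclisation competes. The dithiane must later be removed with oxidising or thiophilic reagents in the presence of a free, easily oxidised resorcinol.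
- Comparison: this road is better in regiochemical certainty for ring B. The chosen plan sets against it that rings A, B and D are bought as arenes and only ring C is built, which makes it much shorter.

**Alternative 3:** The cuts are C5–C6 and C2–C3 of ring B. tert-Butyl keto ester A6 and the enantiopure 2-methylidene ester A7 are joined.
- Forward step: base-mediated Michael addition and Claisen closure give the cyclohexane-1,3-dione A5. Ester cleavage with decarboxylation, dehydrogenation to the resorcinol, ketal removal and debenzylation follow.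
- Merits: two halves of similar size are joined convergently, both arms are placed by construction, and the ring formation is classical enolate chemistry without a precious metal.
- Weak points: in A7 the stereocentre hydrogen is benzylic and γ to the ester, so the alkoxide needed for the annulation can move the double bond into conjugation and erase the stereocentre. Making A7 enantiopure needs its own asymmetric step, and Michael addition to an α-branched acrylate is slow. The dione must be dehydrogenated next to an oxidisable diarylmethine, after two further unmasking operations.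
- Comparison: this road is at least as good in convergence and in regiocontrol of ring B. The chosen plan sets against it that the stereocentre never meets strong base once it is set, and that aromatising a cyclohexa-1,4-diene needs only one equivalent of a mild oxidant at 0 °C.

Key step: step 8

Assumption: (S)-DTBM-SEGPHOS is taken to direct the alkynyl group to the enone face that gives (3S)-8, by analogy with simpler acyclic enones; if the first run shows the opposite sense, the (R)-ligand is used and nothing else changes.

## Route

Step 1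
Reactants: 1 5-bromo-2,4-dihydroxybenzaldehyde
Product: 2 2,4-bis(benzyloxy)-5-bromobenzaldehyde
Conditions: BnBr (2.4 equiv), K2CO3, DMF, 60 °C
Reagents that add atoms: benzyl bromide, BrCc1ccccc1
Why: Williamson ether synthesis; carbonate in DMF deprotonates both phenols, the chelated 2-OH included, and the aldehyde and aryl bromide are inert.

Step 2
Reactants: 3 1-(4-hydroxy-2-methoxyphenyl)ethanone
Product: 4 1-[4-(benzyloxy)-2-methoxyphenyl]ethanone
Conditions: BnBr (1.2 equiv), K2CO3, DMF, 60 °C
Reagents that add atoms: benzyl bromide, BrCc1ccccc1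
Why: Williamson ether synthesis on the only phenol; the methyl ketone is not alkylated under carbonate conditions.

Step 3
Reactants: 2 2,4-bis(benzyloxy)-5-bromobenzaldehyde; 4 1-[4-(benzyloxy)-2-methoxyphenyl]ethanone
Product: 6 (2E)-3-[2,4-bis(benzyloxy)-5-bromophenyl]-1-[4-(benzyloxy)-2-methoxyphenyl]prop-2-en-1-one, via aldol adduct 5 (not isolated)
Conditions: KOH, EtOH/THF, rt
Reagents that add atoms: none
Why: Claisen–Schmidt condensation: the enolate of 4 adds to the non-enolisable aldehyde 2 and adduct 5 loses water by E1cB to the conjugated (E)-enone; benzyl ethers and the aryl bromide are stable to ethanolic KOH.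

Step 4
Reactants: 6 (2E)-3-[2,4-bis(benzyloxy)-5-bromophenyl]-1-[4-(benzyloxy)-2-methoxyphenyl]prop-2-en-1-one; 7 ethynyltri(propan-2-yl)silane
Product: 8 (3S)-3-[2,4-bis(benzyloxy)-5-bromophenyl]-1-[4-(benzyloxy)-2-methoxyphenyl]-5-[tri(propan-2-yl)silyl]pent-4-yn-1-one
Conditions: 7 (2 equiv), [Rh(OAc)(C2H4)2]2 (2.5 mol %), (S)-DTBM-SEGPHOS (6 mol %), 1,4-dioxane, 80 °C
Reagents that add atoms: none
Why: Asymmetric conjugate alkynylation catalysed by monovalent rhodium: an alkynylrhodium formed from 7 and the acetate complex inserts the enone, and protonolysis of the rhodium enolate by a second alkyne releases 8. The C3 stereocentre is set by the chiral bisphosphine, which selects the enone face at the insertion; the bulk of the silyl group and of the ligand suppresses alkyne dimerisation, and the aryl bromide is not touched.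

Step 5
Reactants: 8 (3S)-3-[2,4-bis(benzyloxy)-5-bromophenyl]-1-[4-(benzyloxy)-2-methoxyphenyl]-5-[tri(propan-2-yl)silyl]pent-4-yn-1-one
Product: 9 (3S)-3-[2,4-bis(benzyloxy)-5-bromophenyl]-1-[4-(benzyloxy)-2-methoxyphenyl]-5-[tri(propan-2-yl)silyl]pent-4-yn-1-ol (mixture of C1 epimers)
Conditions: NaBH4, MeOH/THF, 0 °C
Reagents that add atoms: none
Why: Borohydride reduction of the aryl ketone; the carbinol configuration is not controlled and need not be, because this carbon becomes a methylene in step 6.

Step 6
Reactants: 9 (3S)-3-[2,4-bis(benzyloxy)-5-bromophenyl]-1-[4-(benzyloxy)-2-methoxyphenyl]-5-[tri(propan-2-yl)silyl]pent-4-yn-1-ol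
Product: 10 [(3S)-3-[2,4-bis(benzyloxy)-5-bromophenyl]-5-[4-(benzyloxy)-2-methoxyphenyl]pent-1-yn-1-yl]tri(propan-2-yl)silane
Conditions: Et3SiH (3 equiv), TFA (5 equiv), CH2Cl2, −20 → 0 °C
Reagents that add atoms: none
Why: Ionic hydrogenation: TFA ionises the benzylic alcohol to a cation stabilised by the ortho-methoxy and para-benzyloxy groups and Et3SiH delivers hydride. The only arene carbon placed to cyclise onto the cation (C6 of the bromoarene) is meta to both ether oxygens, and the cation lies two carbons from the stereocentre, which is not involved.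

Step 7
Reactants: 10 [(3S)-3-[2,4-bis(benzyloxy)-5-bromophenyl]-5-[4-(benzyloxy)-2-methoxyphenyl]pent-1-yn-1-yl]tri(propan-2-yl)silane
Product: 11 (3R)-3-[2,4-bis(benzyloxy)-5-bromophenyl]-5-[4-(benzyloxy)-2-methoxyphenyl]pent-1-yne
Conditions: TBAF, wet THF, 0 °C → rt
Reagents that add atoms: none
Why: Fluoride-induced protodesilylation of the silylalkyne; at this temperature the benzylic–propargylic C–H is not deprotonated, so no allene forms and the configuration is kept. The descriptor changes from S to R only because the alkynyl branch loses the CIP rank that silicon gave it.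

Step 8
Reactants: 11 (3R)-3-[2,4-bis(benzyloxy)-5-bromophenyl]-5-[4-(benzyloxy)-2-methoxyphenyl]pent-1-yne; 12 2-(trimethylsilyloxy)buta-1,3-diene
Product: 13 {[4-((1R)-1-[2,4-bis(benzyloxy)-5-bromophenyl]-3-[4-(benzyloxy)-2-methoxyphenyl]propyl)cyclohexa-1,4-dien-1-yl]oxy}trimethylsilane
Conditions: 12 (3 equiv), CoBr2(dppe) (10 mol %), Zn (20 mol %), ZnI2 (20 mol %), CH2Cl2, rt; filtration through deactivated silica, used crude
Reagents that add atoms: none
Why: Zinc reduces the divalent cobalt precatalyst to monovalent cobalt and ZnI2 removes a halide, giving a cationic (dppe)cobalt fragment that binds the s-cis diene 12 and the alkyne 11. Oxidative coupling forms the first C–C bond and a vinyl(allyl) complex of trivalent cobalt; reductive elimination forms the second C–C bond and releases 13 with the catalyst. The closest known reaction type is the cobalt-catalysed neutral Diels–Alder reaction of non-activated terminal alkynes with 2-substituted and 2-silyloxy buta-1,3-dienes, which gives 1,4-disubstituted cyclohexa-1,4-dienes. The six-membered ring is closed in an intermolecular [4+2] mode: the terminal alkyne carbon bonds to C1 of 12 and the internal alkyne carbon to C4 of 12. No stereocentre is created, and the existing one is a spectator under neutral, base-free conditions at room temperature. The step needs para and not meta regiochemistry, which the bisphosphine dppe imposes and the branched propargylic substituent reinforces, and it needs cycloaddition to outrun alkyne cyclotrimerisation, which excess 12 and the hindered alkyne should secure. The aryl bromide and benzyl ethers are expected to be spectators, since phosphine-ligated low-valent cobalt in CH2Cl2 should not insert into an aryl–bromine bond at this temperature.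

Step 9
Reactants: 13 {[4-((1R)-1-[2,4-bis(benzyloxy)-5-bromophenyl]-3-[4-(benzyloxy)-2-methoxyphenyl]propyl)cyclohexa-1,4-dien-1-yl]oxy}trimethylsilane
Product: 14 [4-{(1R)-1-[2,4-bis(benzyloxy)-5-bromophenyl]-3-[4-(benzyloxy)-2-methoxyphenyl]propyl}phenoxy]trimethylsilane
Conditions: DDQ (1.0 equiv), PhMe, 0 °C, 15 min; filtration through basic alumina, used crude
Reagents that add atoms: none
Why: Dehydrogenation of a cyclohexa-1,4-diene by DDQ: hydride abstraction from a doubly allylic CH2 and proton loss give the arene, the enol ether oxygen ending as the aryl silyl ether. Aromatisation is far faster than attack on the diarylmethine C–H, so one equivalent at 0 °C is used and the reaction is stopped at once.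

Step 10
Reactants: 14 [4-{(1R)-1-[2,4-bis(benzyloxy)-5-bromophenyl]-3-[4-(benzyloxy)-2-methoxyphenyl]propyl}phenoxy]trimethylsilane
Product: 16 1,5-bis(benzyloxy)-2-bromo-4-{(1R)-1-[4-(benzyloxy)phenyl]-3-[4-(benzyloxy)-2-methoxyphenyl]propyl}benzene, via caesium phenoxide 15 (not isolated)
Conditions: CsF (2 equiv), BnBr (1.5 equiv), DMF, rt
Reagents that add atoms: benzyl bromide, BrCc1ccccc1
Why: Fluoride cleaves the aryl O–Si bond and the phenoxide 15 is benzylated in the same flask (Williamson ether synthesis); the result is a uniformly benzyl-protected bromide with no free phenol to add to the enone in step 12.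

Step 11
Reactants: 17 1-[4-(benzyloxy)phenyl]ethanone
Product: 19 1-[4-(benzyloxy)phenyl]prop-2-en-1-one, via Mannich base 18 (not isolated)
Conditions: (CH2O)n (2 equiv), i-Pr2NH·TFA (1 equiv), TFA (10 mol %), THF, reflux; used at once
Reagents that add atoms: formaldehyde (as paraformaldehyde), C=O
Why: Direct α-methylenation of an aryl methyl ketone: Mannich reaction with the iminium ion from formaldehyde and the secondary amine gives 18, which eliminates the amine to the enone; 19 polymerises on storage and is prepared just before use.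

Step 12
Reactants: 16 1,5-bis(benzyloxy)-2-bromo-4-{(1R)-1-[4-(benzyloxy)phenyl]-3-[4-(benzyloxy)-2-methoxyphenyl]propyl}benzene; 19 1-[4-(benzyloxy)phenyl]prop-2-en-1-one
Product: 20 (2E)-3-(2,4-bis(benzyloxy)-5-{(1R)-1-[4-(benzyloxy)phenyl]-3-[4-(benzyloxy)-2-methoxyphenyl]propyl}phenyl)-1-[4-(benzyloxy)phenyl]prop-2-en-1-one
Conditions: 19 (2 equiv), Pd2(dba)3 (2.5 mol %), [HP(t-Bu)3]BF4 (10 mol %), Cy2NMe (1.5 equiv), 1,4-dioxane, 60 °C
Reagents that add atoms: none
Why: Mizoroki–Heck reaction: oxidative addition of the electron-rich aryl bromide to zerovalent palladium bearing the bulky, electron-rich P(t-Bu)3, syn insertion of the enone and β-hydride elimination give the (E)-enone. This ligand allows a temperature low enough to spare the polymerisable enone.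

Step 13
Reactants: 20 (2E)-3-(2,4-bis(benzyloxy)-5-{(1R)-1-[4-(benzyloxy)phenyl]-3-[4-(benzyloxy)-2-methoxyphenyl]propyl}phenyl)-1-[4-(benzyloxy)phenyl]prop-2-en-1-one
Product: 22 3-(2,4-dihydroxy-5-{(1R)-3-(4-hydroxy-2-methoxyphenyl)-1-(4-hydroxyphenyl)propyl}phenyl)-1-(4-hydroxyphenyl)propan-1-one, via tetrabenzyl dihydrochalcone 21 (not isolated)
Conditions: H2 (1 atm), 10% palladium on carbon, EtOAc/MeOH, rt
Reagents that add atoms: none
Why: Heterogeneous hydrogenation saturates the enone C=C to 21 and then cleaves the four benzyl ethers by hydrogenolysis. The aryl ketone, conjugated to a para-oxygenated ring, is reduced much more slowly in a neutral solvent, and the methine stereocentre is not affected.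

## Compound list

1 | 5-bromo-2,4-dihydroxybenzaldehyde | O=Cc1cc(Br)c(O)cc1O | starting material
2 | 2,4-bis(benzyloxy)-5-bromobenzaldehyde | O=Cc1cc(Br)c(OCc2ccccc2)cc1OCc1ccccc1 | intermediate
3 | 1-(4-hydroxy-2-methoxyphenyl)ethanone | COc1cc(O)ccc1C(C)=O | starting material
4 | 1-[4-(benzyloxy)-2-methoxyphenyl]ethanone | COc1cc(OCc2ccccc2)ccc1C(C)=O | intermediate
5 | 3-[2,4-bis(benzyloxy)-5-bromophenyl]-1-[4-(benzyloxy)-2-methoxyphenyl]-3-hydroxypropan-1-one (racemic aldol adduct, not isolated) | COc1cc(OCc2ccccc2)ccc1C(=O)CC(O)c1cc(Br)c(OCc2ccccc2)cc1OCc1ccccc1 | intermediate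
6 | (2E)-3-[2,4-bis(benzyloxy)-5-bromophenyl]-1-[4-(benzyloxy)-2-methoxyphenyl]prop-2-en-1-one | COc1cc(OCc2ccccc2)ccc1C(=O)/C=C/c1cc(Br)c(OCc2ccccc2)cc1OCc1ccccc1 | intermediate
7 | ethynyltri(propan-2-yl)silane, (triisopropylsilyl)acetylene | C#C[Si](C(C)C)(C(C)C)C(C)C | starting material
8 | (3S)-3-[2,4-bis(benzyloxy)-5-bromophenyl]-1-[4-(benzyloxy)-2-methoxyphenyl]-5-[tri(propan-2-yl)silyl]pent-4-yn-1-one | COc1cc(OCc2ccccc2)ccc1C(=O)C[C@H](C#C[Si](C(C)C)(C(C)C)C(C)C)c1cc(Br)c(OCc2ccccc2)cc1OCc1ccccc1 | intermediate
9 | (3S)-3-[2,4-bis(benzyloxy)-5-bromophenyl]-1-[4-(benzyloxy)-2-methoxyphenyl]-5-[tri(propan-2-yl)silyl]pent-4-yn-1-ol, C1 epimers | COc1cc(OCc2ccccc2)ccc1C(O)C[C@H](C#C[Si](C(C)C)(C(C)C)C(C)C)c1cc(Br)c(OCc2ccccc2)cc1OCc1ccccc1 | intermediate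
10 | [(3S)-3-[2,4-bis(benzyloxy)-5-bromophenyl]-5-[4-(benzyloxy)-2-methoxyphenyl]pent-1-yn-1-yl]tri(propan-2-yl)silane | COc1cc(OCc2ccccc2)ccc1CC[C@H](C#C[Si](C(C)C)(C(C)C)C(C)C)c1cc(Br)c(OCc2ccccc2)cc1OCc1ccccc1 | intermediate
11 | (3R)-3-[2,4-bis(benzyloxy)-5-bromophenyl]-5-[4-(benzyloxy)-2-methoxyphenyl]pent-1-yne | COc1cc(OCc2ccccc2)ccc1CC[C@H](C#C)c1cc(Br)c(OCc2ccccc2)cc1OCc1ccccc1 | intermediate
12 | 2-(trimethylsilyloxy)buta-1,3-diene | C=CC(=C)O[Si](C)(C)C | starting material
13 | {[4-((1R)-1-[2,4-bis(benzyloxy)-5-bromophenyl]-3-[4-(benzyloxy)-2-methoxyphenyl]propyl)cyclohexa-1,4-dien-1-yl]oxy}trimethylsilane | COc1cc(OCc2ccccc2)ccc1CC[C@H](C1=CCC(O[Si](C)(C)C)=CC1)c1cc(Br)c(OCc2ccccc2)cc1OCc1ccccc1 | intermediate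
14 | [4-{(1R)-1-[2,4-bis(benzyloxy)-5-bromophenyl]-3-[4-(benzyloxy)-2-methoxyphenyl]propyl}phenoxy]trimethylsilane | COc1cc(OCc2ccccc2)ccc1CC[C@H](c1ccc(O[Si](C)(C)C)cc1)c1cc(Br)c(OCc2ccccc2)cc1OCc1ccccc1 | intermediate
15 | caesium 4-{(1R)-1-[2,4-bis(benzyloxy)-5-bromophenyl]-3-[4-(benzyloxy)-2-methoxyphenyl]propyl}phenolate (not isolated) | COc1cc(OCc2ccccc2)ccc1CC[C@H](c1ccc([O-])cc1)c1cc(Br)c(OCc2ccccc2)cc1OCc1ccccc1.[Cs+] | intermediate
16 | 1,5-bis(benzyloxy)-2-bromo-4-{(1R)-1-[4-(benzyloxy)phenyl]-3-[4-(benzyloxy)-2-methoxyphenyl]propyl}benzene | COc1cc(OCc2ccccc2)ccc1CC[C@H](c1ccc(OCc2ccccc2)cc1)c1cc(Br)c(OCc2ccccc2)cc1OCc1ccccc1 | intermediate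
17 | 1-[4-(benzyloxy)phenyl]ethanone | CC(=O)c1ccc(OCc2ccccc2)cc1 | starting material
18 | 1-[4-(benzyloxy)phenyl]-3-[di(propan-2-yl)amino]propan-1-one (Mannich base, not isolated) | CC(C)N(CCC(=O)c1ccc(OCc2ccccc2)cc1)C(C)C | intermediate
19 | 1-[4-(benzyloxy)phenyl]prop-2-en-1-one | C=CC(=O)c1ccc(OCc2ccccc2)cc1 | intermediate
20 | (2E)-3-(2,4-bis(benzyloxy)-5-{(1R)-1-[4-(benzyloxy)phenyl]-3-[4-(benzyloxy)-2-methoxyphenyl]propyl}phenyl)-1-[4-(benzyloxy)phenyl]prop-2-en-1-one | COc1cc(OCc2ccccc2)ccc1CC[C@H](c1ccc(OCc2ccccc2)cc1)c1cc(/C=C/C(=O)c2ccc(OCc3ccccc3)cc2)c(OCc2ccccc2)cc1OCc1ccccc1 | intermediate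
21 | 3-(2,4-bis(benzyloxy)-5-{(1R)-1-[4-(benzyloxy)phenyl]-3-[4-(benzyloxy)-2-methoxyphenyl]propyl}phenyl)-1-[4-(benzyloxy)phenyl]propan-1-one (not isolated) | COc1cc(OCc2ccccc2)ccc1CC[C@H](c1ccc(OCc2ccccc2)cc1)c1cc(CCC(=O)c2ccc(OCc3ccccc3)cc2)c(OCc2ccccc2)cc1OCc1ccccc1 | intermediate
22 | 3-(2,4-dihydroxy-5-{(1R)-3-(4-hydroxy-2-methoxyphenyl)-1-(4-hydroxyphenyl)propyl}phenyl)-1-(4-hydroxyphenyl)propan-1-one | COc1cc(O)ccc1CC[C@H](c1ccc(O)cc1)c1cc(CCC(=O)c2ccc(O)cc2)c(O)cc1O | target

## Step count and risks

Total step count: 13. Longest linear sequence: 11 steps (1 → 2 → 6 → 8 → 9 → 10 → 11 → 13 → 14 → 16 → 20 → 22); steps 2 and 11 are side branches.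

**Step 8 (key step).**
- What may go wrong: cyclotrimerisation of the alkyne competing with cycloaddition; loss of para regiocontrol because the propargylic carbon carries a bulky, ether-rich aryl group; insertion of low-valent cobalt into the aryl–bromine bond; hydrolysis of the silyl enol ether by ZnI2 and traces of water.
- Fallback: it gives up the ring construction, sets out from chalcone 6 and returns at 16. Rhodium-catalysed asymmetric 1,4-addition of commercial 4-(benzyloxy)phenylboronic acid to 6 (Hayashi–Miyaura reaction; [RhCl(C2H4)2]2, chiral diene ligand, aqueous KOH, 1,4-dioxane) would give (3R)-3-[2,4-bis(benzyloxy)-5-bromophenyl]-3-[4-(benzyloxy)phenyl]-1-[4-(benzyloxy)-2-methoxyphenyl]propan-1-one F1. NaBH4 would give (3R)-3-[2,4-bis(benzyloxy)-5-bromophenyl]-3-[4-(benzyloxy)phenyl]-1-[4-(benzyloxy)-2-methoxyphenyl]propan-1-ol F2 as C1 epimers, and Et3SiH/TFA as in step 6 would give 16. This path is held in reserve because an aryl group must insert at the hindered β-carbon of 6, where the main route asks only for a linear alkynyl group.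

**Step 4.**
- What may go wrong: low conversion, because enone 6 carries donor-substituted rings at both ends and an ortho-benzyloxy group at the β-aryl ring, so alkyne dimerisation can take over; insufficient facial selectivity on a β-aryl enone.
- Fallback: it sets out from aldehyde 2 and returns at alcohol 9. Wittig reaction of 2 with (triphenylphosphoranylidene)acetaldehyde would give (2E)-3-[2,4-bis(benzyloxy)-5-bromophenyl]prop-2-enal F3. The same rhodium/DTBM-SEGPHOS alkynylation with 7, now on a more electrophilic enal (MeOH, 40 °C), would give (3S)-3-[2,4-bis(benzyloxy)-5-bromophenyl]-5-[tri(propan-2-yl)silyl]pent-4-ynal F4. Benzylation of commercial 4-bromo-3-methoxyphenol would give 4-(benzyloxy)-1-bromo-2-methoxybenzene F5, and its Grignard reagent [4-(benzyloxy)-2-methoxyphenyl]magnesium bromide F6 (Mg, THF) would add to F4 at −78 °C to give 9. Ring A is then attached by carbonyl addition and the acceptor no longer carries the deactivating aryl ketone.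

**Step 6.**
- What may go wrong: capture of the benzylic cation by an arene (Friedel–Crafts alkylation between molecules), elimination to the styrene followed by oligomerisation, or acid cleavage of a benzyl ether on the electron-rich rings.
- Fallback: it sets out from ketone 8 and returns at 10 with no cationic intermediate. Condensation of 8 with 4-methylbenzenesulfonohydrazide would give N'-{(3S)-3-[2,4-bis(benzyloxy)-5-bromophenyl]-1-[4-(benzyloxy)-2-methoxyphenyl]-5-[tri(propan-2-yl)silyl]pent-4-yn-1-ylidene}-4-methylbenzenesulfonohydrazide F7. Reduction with catecholborane and decomposition with NaOAc·3H2O (Caglioti-type tosylhydrazone reduction) would give 10.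

**Step 9.**
- What may go wrong: over-oxidation by hydride abstraction from the diarylmethine C–H, which would destroy the stereocentre; early loss of the silyl group followed by oxidation of the phenol.
- Fallback: it sets out from 13 and returns at 16. Saegusa–Ito oxidation (Pd(OAc)2, MeCN, rt) acts only at the silyl enol ether and would give 4-{(1R)-1-[2,4-bis(benzyloxy)-5-bromophenyl]-3-[4-(benzyloxy)-2-methoxyphenyl]propyl}cyclohexa-2,4-dien-1-one F8. This tautomerises to 4-{(1R)-1-[2,4-bis(benzyloxy)-5-bromophenyl]-3-[4-(benzyloxy)-2-methoxyphenyl]propyl}phenol F9, and benzylation (BnBr, K2CO3, DMF) would give 16.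

**Step 12.**
- What may go wrong: polymerisation of enone 19 outrunning a slow oxidative addition at a bromide that is ortho and para to ether oxygens; protodebromination.
- Fallback: it sets out from 16 and returns at 20. Bromine–lithium exchange (n-BuLi, THF, −78 °C) would give (2,4-bis(benzyloxy)-5-{(1R)-1-[4-(benzyloxy)phenyl]-3-[4-(benzyloxy)-2-methoxyphenyl]propyl}phenyl)lithium F10, and DMF would give 2,4-bis(benzyloxy)-5-{(1R)-1-[4-(benzyloxy)phenyl]-3-[4-(benzyloxy)-2-methoxyphenyl]propyl}benzaldehyde F11. Claisen–Schmidt condensation of F11 with ketone 17 (KOH, EtOH/THF) would pass through 3-(2,4-bis(benzyloxy)-5-{(1R)-1-[4-(benzyloxy)phenyl]-3-[4-(benzyloxy)-2-methoxyphenyl]propyl}phenyl)-1-[4-(benzyloxy)phenyl]-3-hydroxypropan-1-one F12 and give 20. No vinyl ketone is needed on this path.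

**Step 13.**
- What may go wrong: over-reduction of the aryl ketone during the long exposure needed to cleave four benzyl ethers, or incomplete debenzylation as the product becomes polar and binds to the catalyst.
- Fallback: it sets out from 20 and ends at 22. Hydrogenation over palladium on carbon poisoned with diphenyl sulfide would saturate only the C=C and give 21, now isolated. BCl3 with pentamethylbenzene in CH2Cl2 at −78 °C would then remove the four benzyl groups without hydrogen and without touching the ketone or the methyl ether. This fallback makes no compound outside the compound list (entry F0).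

## Further compounds

F1 | step 8 | (3R)-3-[2,4-bis(benzyloxy)-5-bromophenyl]-3-[4-(benzyloxy)phenyl]-1-[4-(benzyloxy)-2-methoxyphenyl]propan-1-one | COc1cc(OCc2ccccc2)ccc1C(=O)C[C@H](c1ccc(OCc2ccccc2)cc1)c1cc(Br)c(OCc2ccccc2)cc1OCc1ccccc1
F2 | step 8 | (3R)-3-[2,4-bis(benzyloxy)-5-bromophenyl]-3-[4-(benzyloxy)phenyl]-1-[4-(benzyloxy)-2-methoxyphenyl]propan-1-ol, C1 epimers | COc1cc(OCc2ccccc2)ccc1C(O)C[C@H](c1ccc(OCc2ccccc2)cc1)c1cc(Br)c(OCc2ccccc2)cc1OCc1ccccc1
F3 | step 4 | (2E)-3-[2,4-bis(benzyloxy)-5-bromophenyl]prop-2-enal | O=C/C=C/c1cc(Br)c(OCc2ccccc2)cc1OCc1ccccc1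
F4 | step 4 | (3S)-3-[2,4-bis(benzyloxy)-5-bromophenyl]-5-[tri(propan-2-yl)silyl]pent-4-ynal | O=CC[C@H](C#C[Si](C(C)C)(C(C)C)C(C)C)c1cc(Br)c(OCc2ccccc2)cc1OCc1ccccc1
F5 | step 4 | 4-(benzyloxy)-1-bromo-2-methoxybenzene | COc1cc(OCc2ccccc2)ccc1Br
F6 | step 4 | [4-(benzyloxy)-2-methoxyphenyl]magnesium bromide | COc1cc(OCc2ccccc2)ccc1[Mg]Br
F7 | step 6 | N'-{(3S)-3-[2,4-bis(benzyloxy)-5-bromophenyl]-1-[4-(benzyloxy)-2-methoxyphenyl]-5-[tri(propan-2-yl)silyl]pent-4-yn-1-ylidene}-4-methylbenzenesulfonohydrazide | COc1cc(OCc2ccccc2)ccc1C(C[C@H](C#C[Si](C(C)C)(C(C)C)C(C)C)c1cc(Br)c(OCc2ccccc2)cc1OCc1ccccc1)=NNS(=O)(=O)c1ccc(C)cc1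
F8 | step 9 | 4-{(1R)-1-[2,4-bis(benzyloxy)-5-bromophenyl]-3-[4-(benzyloxy)-2-methoxyphenyl]propyl}cyclohexa-2,4-dien-1-one | COc1cc(OCc2ccccc2)ccc1CC[C@H](C1=CCC(=O)C=C1)c1cc(Br)c(OCc2ccccc2)cc1OCc1ccccc1
F9 | step 9 | 4-{(1R)-1-[2,4-bis(benzyloxy)-5-bromophenyl]-3-[4-(benzyloxy)-2-methoxyphenyl]propyl}phenol | COc1cc(OCc2ccccc2)ccc1CC[C@H](c1ccc(O)cc1)c1cc(Br)c(OCc2ccccc2)cc1OCc1ccccc1
F10 | step 12 | (2,4-bis(benzyloxy)-5-{(1R)-1-[4-(benzyloxy)phenyl]-3-[4-(benzyloxy)-2-methoxyphenyl]propyl}phenyl)lithium | COc1cc(OCc2ccccc2)ccc1CC[C@H](c1ccc(OCc2ccccc2)cc1)c1cc([Li])c(OCc2ccccc2)cc1OCc1ccccc1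
F11 | step 12 | 2,4-bis(benzyloxy)-5-{(1R)-1-[4-(benzyloxy)phenyl]-3-[4-(benzyloxy)-2-methoxyphenyl]propyl}benzaldehyde | COc1cc(OCc2ccccc2)ccc1CC[C@H](c1ccc(OCc2ccccc2)cc1)c1cc(C=O)c(OCc2ccccc2)cc1OCc1ccccc1
F12 | step 12 | 3-(2,4-bis(benzyloxy)-5-{(1R)-1-[4-(benzyloxy)phenyl]-3-[4-(benzyloxy)-2-methoxyphenyl]propyl}phenyl)-1-[4-(benzyloxy)phenyl]-3-hydroxypropan-1-one, carbinol epimers | COc1cc(OCc2ccccc2)ccc1CC[C@H](c1ccc(OCc2ccccc2)cc1)c1cc(C(O)CC(=O)c2ccc(OCc3ccccc3)cc2)c(OCc2ccccc2)cc1OCc1ccccc1
F0 | step 13 | none | none
A1 | alternative 1 | 7-(benzyloxy)-4-[4-(benzyloxy)phenyl]chroman-2-one, single C4 enantiomer | O=C1C[C@H](c2ccc(OCc3ccccc3)cc2)c2ccc(OCc3ccccc3)cc2O1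
A2 | alternative 1 | 3,3-bis[4-(benzyloxy)phenyl]propanoic acid | O=C(O)CC(c1ccc(OCc2ccccc2)cc1)c1ccc(OCc2ccccc2)cc1
A3 | alternative 2 | free resorcinol with both arms, ketone masked as 1,3-dithiane | COc1cc(OCc2ccccc2)ccc1CC[C@H](c1ccc(OCc2ccccc2)cc1)c1cc(CCC2(SCCCS2)c2ccc(OCc3ccccc3)cc2)c(O)cc1O
A4 | alternative 2 | open-chain 1,3-diketone dimethyl acetal carrying the stereocentre and the dithiane arm (epimers at the arm-bearing carbon) | COc1cc(OCc2ccccc2)ccc1CC[C@H](c1ccc(OCc2ccccc2)cc1)CC(=O)CC(=O)C(CCC1(SCCCS1)c1ccc(OCc2ccccc2)cc1)C(OC)OC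
A5 | alternative 3 | 4,6-disubstituted cyclohexane-1,3-dione with a tert-butyl ester at the arm-bearing carbon (ring diastereomers) | COc1cc(OCc2ccccc2)ccc1CC[C@H](c1ccc(OCc2ccccc2)cc1)C1CC(CCC2(OCCO2)c2ccc(OCc3ccccc3)cc2)(C(=O)OC(C)(C)C)C(=O)CC1=O
A6 | alternative 3 | tert-butyl 2-acetyl-4-{2-[4-(benzyloxy)phenyl]-1,3-dioxolan-2-yl}butanoate | CC(=O)C(CCC1(OCCO1)c1ccc(OCc2ccccc2)cc1)C(=O)OC(C)(C)C
A7 | alternative 3 | methyl (3R)-3-[4-(benzyloxy)phenyl]-5-[4-(benzyloxy)-2-methoxyphenyl]-2-methylidenepentanoate | COc1cc(OCc2ccccc2)ccc1CC[C@H](c1ccc(OCc2ccccc2)cc1)C(=C)C(=O)OC
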